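The north-east run held far more protic impurity than the north-west run, 1.7 mM against 0.082 mM, yet at 8.00 h its target stood 3.7 percentage points lower, and we want to turn that comparison into a price per molecule of impurity.

the same everywhere: starting material 10 mM; gas phase 2.6 mM (held)
- north-west: protic impurity 0.082 mM; run made earlier
- north-east: protic impurity 1.7 mM; run made earlier
- Friday's: protic impurity 0.120 mM; time 8.0 h
- Tuesday's: protic impurity 0.250 mM; time 8.0 h
- Saturday's: protic impurity 0.500 mM; time 8.0 h
- Monday's: protic impurity 1.00 mM; time 8.0 h
- Wednesday's: protic impurity 2.00 mM; time 8.0 h

| run | time / h | target / % |
|---|---|---|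
| north-west | 1.00 | 4.7 |
| north-west | 2.50 | 15.0 |
| north-west | 3.00 | 16.4 |
| north-west | 5.00 | 24.6 |
| north-west | 6.00 | 27.1 |
| north-west | 8.00 | 30.3 |
| north-east | 0.417 | 0.7 |
| north-east | 1.33 | 5.6 |
| north-east | 2.50 | 11.8 |
| north-east | 3.00 | 14.5 |
| north-east | 5.00 | 21.5 |
| north-east | 6.00 | 23.3 |
| north-east | 8.00 | 26.6 |

(scatter of a reading: 0.5 percentage points)

- at the start none of the gas phase is in solution
- "hardly changes" means that all values lie within two and a half points (for a concentration: within two and a half percent of the largest)

- amount of target at the end, in percent of the starting material charged for Friday's, Tuesday's, Saturday's, Monday's, Wednesday's, in this order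
- the course of these numbers from the first flask to the last (rises all the way / rises, then falls / hardly changes / falls, then rises / falls all the way)

We build the flask up one process at a time, following one molecule at each fork.

1. Take the main step first, starting material meeting the gas to give target: in the north-west run the target gained 10 points between 1.00 h and 2.50 h, and that pace held to 8.00 h would give 54.9%.

2. Now add a rival, a competing step: the same run reads 30.3% at 8.00 h, its pace over the last 2.00 h having fallen to a quarter of the early one, while 69.7% of the charge was not standing as target, so we suppose that something else takes starting material or target away, a supposition that these readings of target do not prove.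

3. Last comes the impurity, and we price it by the toll, the molecules of target missing at 8.00 h for each further molecule of impurity charged: 0.229, about a quarter of a molecule, and a rough reading, since it rests on two readings each good to 0.5 points.

4. We charge the same toll on every flask, starting from the north-west reading, which gives us 30.2% for Friday's and 25.9% for Wednesday's, a row that falls all the way, with Wednesday's charge lying beyond the runs we have.

The forecast, with the impurity acting “like a weak poison”, lies next to ours without being the same: 30.1%, 29.8%, 29.2%, 28.2%, 26%, and falls all the way.

The flasks give 29.5%, 29.3%, 29.0%, 28.3%, 27.0%, and the course falls all the way.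

    starting material + dissolved gas ⇌ target (K = 7300 L mol⁻¹, k = 62.3 L mol⁻¹ h⁻¹)
    starting material → side product (k = 0.181 h⁻¹)
    dissolved gas + protic impurity → quenched reagent (k = 353 L mol⁻¹ h⁻¹)
    target → over-reaction product (k = 0.0135 h⁻¹)
    gas phase ⇌ dissolved gas, rate k5*(csat - [dissolved gas]) (kL = 1.06 h⁻¹)

In Friday's flask, at 4.00 h, 33.0% of the starting material remained and 45.2% was already side product, and by 8.00 h the quench had taken nearly all of the impurity, leaving 0.433% of its charge. Wednesday's flask held less dissolved gas at 4.00 h, 1.85 mM against Friday's 2.08 mM, but had 2.39 mM by 8.00 h, level with Friday's, with 1.99 mM of quenched reagent formed. Between these two flasks the toll comes to 0.133. Charged on Monday's 28.3%, the earlier toll puts Wednesday's at 26.0%, and Wednesday's flask stood at 27.0%.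

Readings and results are calculated with constants of no real substance; the scatter is artificial.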